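**Retrosynthetic overview**
1. Ring B is closed last: C2=C3 by intramolecular Knoevenagel condensation of a C1 β-keto ester onto the C3 ketone. The β-keto ester comes from Claisen-type acylation of methyl acetate enolate by a C1 Weinreb amide.
2. The C5 and C8 methyl esters come from CH2OH and CHO groups. The C6 hexadecyl chain comes from Negishi coupling of a C6–C7 enol triflate.
3. Ring A is formed first: intermolecular Michael addition of the kinetic dienolate of an enone ketal to (5R)-menthyloxyfuranone, then intramolecular Michael closure (sets C8, C8a, C4a). C5 is set by anti hydroxymethylation.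
4. The enone ketal comes from methyl acetoacetate and 1-bromopentadecane; the furanone from furfural and (−)-menthol.
5. Ring order: ring A (carried on a temporary γ-lactone acetal), then ring B.

Assumption: the SMILES defines the target as (4aR,5S,8R,8aS); intermediates carry the target's locants (C1–C8a) for the corresponding atoms.

**Route**

Step 1
Reactants: 1 methyl acetoacetate; 2 1-bromopentadecane
Product: 4 methyl 3-oxononadecanoate, via acetoacetate dianion 3 (not isolated)
Conditions: NaH, THF, 0 °C; n-BuLi, 0 °C; then 2, 0 °C → rt; dilute HCl work-up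
Reagents that add atoms: none
Why: γ-Alkylation of the acetoacetate dianion occurs only at the more basic terminal carbon and gives the C16 chain on the ketone.

Step 2
Reactants: 4 methyl 3-oxononadecanoate
Product: 5 methyl 2-(2-hexadecyl-1,3-dioxolan-2-yl)acetate
Conditions: HOCH2CH2OH, TsOH (cat.), PhH, reflux, Dean–Stark
Reagents that add atoms: ethylene glycol OCCO
Why: Acid-catalysed ketalisation with water removal masks the ketone and leaves the ester untouched.

Step 3
Reactants: 5 methyl 2-(2-hexadecyl-1,3-dioxolan-2-yl)acetate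
Product: 6 2-(2-hexadecyl-1,3-dioxolan-2-yl)acetaldehyde
Conditions: i-Bu2AlH (1.1 equiv), CH2Cl2, −78 °C; Rochelle salt work-up
Reagents that add atoms: none
Why: Partial ester reduction stops at the aldehyde because the chelated tetrahedral aluminate is stable at −78 °C.

Step 4
Reactants: 6 2-(2-hexadecyl-1,3-dioxolan-2-yl)acetaldehyde; 7 1-(triphenyl-λ5-phosphanylidene)propan-2-one
Product: 8 (E)-5-(2-hexadecyl-1,3-dioxolan-2-yl)pent-3-en-2-one
Conditions: CH2Cl2, rt → 40 °C
Reagents that add atoms: none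
Why: Wittig olefination with a stabilised ylide gives the E-enone under neutral conditions that spare the β-ketal aldehyde.

Step 5
Reactants: 9 furfural
Product: 10 5-hydroxyfuran-2(5H)-one
Conditions: O2, hν, rose bengal (cat.), MeOH, rt
Reagents that add atoms: oxygen O=O
Why: Singlet-oxygen [4+2] photooxygenation of the furan and methanolysis of the endoperoxide expel the formyl carbon and give the hydroxybutenolide.

Step 6
Reactants: 10 5-hydroxyfuran-2(5H)-one; 11 (−)-menthol
Product: 12 (5R)-5-(l-menthyloxy)furan-2(5H)-one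
Conditions: CSA (cat.), PhH, reflux (−H2O); crystallise (petroleum ether, −20 °C); mother liquor re-equilibrated with acid and recrystallised
Reagents that add atoms: none
Why: Acid-catalysed acetalisation gives both C5 epimers, and crystallisation with acid-mediated epimerisation of the mother liquor funnels the material to the (5R)-acetal.

Step 7
Reactants: 8 (E)-5-(2-hexadecyl-1,3-dioxolan-2-yl)pent-3-en-2-one; 12 (5R)-5-(l-menthyloxy)furan-2(5H)-one
Product: 16 cis-fused lactone acetal trimethylsilyl enol ether (C5=C6), via lithium dienolate 13 (not isolated), via Michael adduct lactone enolate 14 (not isolated), via bicyclic lithium enolate 15 (not isolated)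
Conditions: LiN(i-Pr)2, THF, −78 °C; then 12, −78 → −20 °C; Me3SiCl, Et3N, −78 °C → rt; used crude
Reagents that add atoms: chlorotrimethylsilane C[Si](C)(C)Cl
Why: The kinetic cross-conjugated dienolate adds to the butenolide anti to the menthyloxy group (intermolecular Michael addition, sets C8), the lactone enolate closes ring A by intramolecular Michael addition through a lithium-chelated endo-type arrangement (cis fusion at C8a, C4a side chain cis to the lactone), and O-silylation fixes the C5=C6 enolate regiochemistry.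

Step 8
Reactants: 16 cis-fused lactone acetal trimethylsilyl enol ether
Product: 17 C5-hydroxymethyl C6-ketone
Conditions: aq. CH2O (37%), Yb(OTf)3 (10 mol %), THF, rt
Reagents that add atoms: formaldehyde C=O
Why: In this aqueous Mukaiyama aldol reaction formaldehyde attacks C5 from the convex face, opposite the C4a side chain and the lactone, which gives the C4a/C5 trans relationship.

Step 9
Reactants: 17 C5-hydroxymethyl C6-ketone
Product: 18 C5-(tert-butyldimethylsilyloxymethyl) C6-ketone
Conditions: TBSCl, imidazole, DMF, rt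
Reagents that add atoms: tert-butyldimethylsilyl chloride CC(C)(C)[Si](C)(C)Cl
Why: Silyl protection of the primary alcohol blocks retro-aldol and elimination pathways before enolate chemistry.

Step 10
Reactants: 18 C5-(tert-butyldimethylsilyloxymethyl) C6-ketone
Product: 20 C6–C7 enol triflate, via kinetic lithium enolate 19 (not isolated)
Conditions: LiN(i-Pr)2, THF, −78 °C; PhNTf2, −78 → 0 °C
Reagents that add atoms: N-phenylbis(trifluoromethanesulfonimide) O=S(=O)(N(c1ccccc1)S(=O)(=O)C(F)(F)F)C(F)(F)F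
Why: Kinetic deprotonation takes the unhindered C7 methylene and not the C5 methine, so O-triflation fixes the future C6=C7 alkene without touching C5.

Step 11
Reactants: 21 1-iodohexadecane
Product: 22 hexadecylzinc iodide (THF solution used directly)
Conditions: Zn dust, LiCl, THF, 50 °C
Reagents that add atoms: zinc [Zn]
Why: LiCl-promoted direct zinc insertion into the primary C–I bond gives an organozinc that tolerates lactones and acetals.

Step 12
Reactants: 20 C6–C7 enol triflate; 22 hexadecylzinc iodide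
Product: 23 C6-hexadecyl lactone acetal silyl ether
Conditions: Pd(dppf)Cl2 (5 mol %), THF/NMP, 50 °C
Reagents that add atoms: none
Why: Negishi cross-coupling of the alkenyl triflate with the primary alkylzinc installs the C6 chain with the double bond held at C6=C7 and no stereocentre involved.

Step 13
Reactants: 23 C6-hexadecyl lactone acetal silyl ether
Product: 24 C5-hydroxymethyl lactone acetal
Conditions: HF·pyridine, THF/pyridine, 0 °C → rt
Reagents that add atoms: none
Why: Buffered fluoride desilylation frees the primary alcohol while the ketal and the acylal survive.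

Step 14
Reactants: 24 C5-hydroxymethyl lactone acetal
Product: 25 C8-formyl C5-hydroxymethyl C1 Weinreb amide
Conditions: MeNH(OMe)·HCl, AlMe3, CH2Cl2, 0 °C → rt; Rochelle salt work-up; used crude
Reagents that add atoms: N,O-dimethylhydroxylamine hydrochloride CNOC.Cl
Why: Weinreb aminolysis at the lactone carbonyl lets the acylal collapse to the C8 aldehyde and menthol under non-basic conditions, so C8 and C8a keep their configuration.

Step 15
Reactants: 25 C8-formyl C5-hydroxymethyl C1 Weinreb amide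
Product: 26 C5,C8-dicarboxylic acid
Conditions: TEMPO (20 mol %), PhI(OAc)2 (3.5 equiv), MeCN/pH 7 buffer, 0 °C → rt
Reagents that add atoms: water O
Why: Oxoammonium (TEMPO) oxidation takes the alcohol and the aldehyde hydrate to carboxylic acids without base, so the allylic α-stereocentres are not epimerised.

Step 16
Reactants: 26 C5,C8-dicarboxylic acid
Product: 27 C5,C8-dimethyl ester C1 Weinreb amide
Conditions: Me3SiCHN2, MeOH/PhMe, 0 °C
Reagents that add atoms: (trimethylsilyl)diazomethane C[Si](C)(C)C=[N+]=[N-]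
Why: Diazoalkane O-methylation esterifies both acids under neutral conditions.

Step 17
Reactants: 27 C5,C8-dimethyl ester C1 Weinreb amide; 28 methyl acetate
Product: 30 C1 β-keto ester, via methyl acetate lithium enolate 29 (not isolated)
Conditions: LiN(i-Pr)2, 28, THF, −78 °C; then 27, −78 → −40 °C; AcOH quench at −78 °C
Reagents that add atoms: none
Why: In this crossed Claisen-type condensation the ester enolate is acylated by the Weinreb amide, whose chelated tetrahedral adduct prevents over-addition, while the methyl esters do not react at this temperature.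

Step 18
Reactants: 30 C1 β-keto ester
Product: 32 trimethyl (4aR,5S,8R,8aS)-3,6-dihexadecyl-1-oxo-1,4,4a,5,8,8a-hexahydronaphthalene-2,5,8-tricarboxylate, via diketo ester 31 (not isolated)
Conditions: 1 M HCl, THF, rt; then piperidine, AcOH (cat.), PhMe, 4 Å MS, 40 °C
Reagents that add atoms: none
Why: Acid removes the dioxolane and the β-keto ester methylene then condenses with the C3 ketone (intramolecular Knoevenagel condensation), closing ring B with no new stereocentre.

**Compound list**
1 | methyl acetoacetate | CC(=O)CC(=O)OC | starting material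
2 | 1-bromopentadecane | CCCCCCCCCCCCCCCBr | starting material
3 | sodium lithium dianion of methyl acetoacetate | C=C(O[Li])C=C(O[Na])OC | intermediate
4 | methyl 3-oxononadecanoate | CCCCCCCCCCCCCCCCC(=O)CC(=O)OC | intermediate
5 | methyl 2-(2-hexadecyl-1,3-dioxolan-2-yl)acetate | CCCCCCCCCCCCCCCCC1(CC(=O)OC)OCCO1 | intermediate
6 | 2-(2-hexadecyl-1,3-dioxolan-2-yl)acetaldehyde | CCCCCCCCCCCCCCCCC1(CC=O)OCCO1 | intermediate
7 | 1-(triphenyl-λ5-phosphanylidene)propan-2-one | CC(=O)C=P(c1ccccc1)(c1ccccc1)c1ccccc1 | starting material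
8 | (E)-5-(2-hexadecyl-1,3-dioxolan-2-yl)pent-3-en-2-one | CC(=O)/C=C/CC1(CCCCCCCCCCCCCCCC)OCCO1 | intermediate
9 | furfural | O=Cc1ccco1 | starting material
10 | 5-hydroxyfuran-2(5H)-one (racemic hemiacetal) | O=C1C=CC(O)O1 | intermediate
11 | (−)-menthol, (1R,2S,5R)-2-isopropyl-5-methylcyclohexanol | CC(C)[C@@H]1CC[C@@H](C)C[C@H]1O | starting material
12 | (5R)-5-{[(1R,2S,5R)-2-isopropyl-5-methylcyclohexyl]oxy}furan-2(5H)-one | O=C1C=C[C@H](O[C@@H]2C[C@H](C)CC[C@H]2C(C)C)O1 | intermediate
13 | kinetic cross-conjugated lithium dienolate of 8 (CH2=C(OLi)–CH=CH–, E) | C=C(O[Li])/C=C/CC1(CCCCCCCCCCCCCCCC)OCCO1 | intermediate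
14 | lithium lactone enolate of the Michael adduct: butenolide C4 (future C8) bears the CH2–CO–CH=CH–CH2–ketal chain trans to the menthyloxy group | O=C(C[C@@H]1C=C(O[Li])O[C@H]1O[C@@H]2C[C@H](C)CC[C@H]2C(C)C)/C=C/CC3(CCCCCCCCCCCCCCCC)OCCO3 | intermediate
15 | bicyclic lithium enolate (C5=C6–OLi); ring A cis-fused to the lactone, C4a side chain cis to the lactone | [Li]OC1=C[C@H](CC2(CCCCCCCCCCCCCCCC)OCCO2)[C@@H]3C(=O)O[C@@H](O[C@@H]4C[C@H](C)CC[C@H]4C(C)C)[C@@H]3C1 | intermediate
16 | (3R)-7-[(2-hexadecyl-1,3-dioxolan-2-yl)methyl]-3-(l-menthyloxy)-5-(trimethylsilyloxy)-3a,4,7,7a-tetrahydroisobenzofuran-1(3H)-one; H-3a, H-7a and H-7 all cis, menthyloxy trans to C4 | C[Si](C)(C)OC1=C[C@H](CC2(CCCCCCCCCCCCCCCC)OCCO2)[C@@H]3C(=O)O[C@@H](O[C@@H]4C[C@H](C)CC[C@H]4C(C)C)[C@@H]3C1 | intermediate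
17 | 7-[(2-hexadecyl-1,3-dioxolan-2-yl)methyl]-6-(hydroxymethyl)-3-(l-menthyloxy)hexahydroisobenzofuran-1,5-dione; as 16, CH2OH at C6 trans to the C7 side chain | O=C1[C@@H](CO)[C@H](CC2(CCCCCCCCCCCCCCCC)OCCO2)[C@@H]3C(=O)O[C@@H](O[C@@H]4C[C@H](C)CC[C@H]4C(C)C)[C@@H]3C1 | intermediate
18 | tert-butyldimethylsilyl ether of 17 | O=C1[C@@H](CO[Si](C)(C)C(C)(C)C)[C@H](CC2(CCCCCCCCCCCCCCCC)OCCO2)[C@@H]3C(=O)O[C@@H](O[C@@H]4C[C@H](C)CC[C@H]4C(C)C)[C@@H]3C1 | intermediate
19 | kinetic lithium enolate of 18 (C6–OLi, C6=C7) | [Li]OC1=C[C@H]2[C@H](O[C@@H]3C[C@H](C)CC[C@H]3C(C)C)OC(=O)[C@H]2[C@@H](CC4(CCCCCCCCCCCCCCCC)OCCO4)[C@@H]1CO[Si](C)(C)C(C)(C)C | intermediate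
20 | C6–C7 enol triflate of 18 (stereocentres as 18) | O=S(=O)(OC1=C[C@H]2[C@H](O[C@@H]3C[C@H](C)CC[C@H]3C(C)C)OC(=O)[C@H]2[C@@H](CC4(CCCCCCCCCCCCCCCC)OCCO4)[C@@H]1CO[Si](C)(C)C(C)(C)C)C(F)(F)F | intermediate
21 | 1-iodohexadecane | CCCCCCCCCCCCCCCCI | starting material
22 | hexadecylzinc iodide | CCCCCCCCCCCCCCCC[Zn]I | intermediate
23 | C6-hexadecyl cyclohexene cis-fused to the menthyloxy lactone acetal; C5 CH2OTBS trans to the C4a side chain | CCCCCCCCCCCCCCCCC1=C[C@H]2[C@H](O[C@@H]3C[C@H](C)CC[C@H]3C(C)C)OC(=O)[C@H]2[C@@H](CC4(CCCCCCCCCCCCCCCC)OCCO4)[C@@H]1CO[Si](C)(C)C(C)(C)C | intermediate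
24 | primary alcohol from 23 (C5 CH2OH) | CCCCCCCCCCCCCCCCC1=C[C@H]2[C@H](O[C@@H]3C[C@H](C)CC[C@H]3C(C)C)OC(=O)[C@H]2[C@@H](CC4(CCCCCCCCCCCCCCCC)OCCO4)[C@@H]1CO | intermediate
25 | 2-formyl-4-hexadecyl-6-[(2-hexadecyl-1,3-dioxolan-2-yl)methyl]-5-(hydroxymethyl)-N-methoxy-N-methylcyclohex-3-ene-1-carboxamide; 1,2-cis, 1,6-cis, 5,6-trans | CCCCCCCCCCCCCCCCC1=C[C@@H](C=O)[C@@H](C(=O)N(C)OC)[C@@H](CC2(CCCCCCCCCCCCCCCC)OCCO2)[C@@H]1CO | intermediate
26 | 3-hexadecyl-5-[(2-hexadecyl-1,3-dioxolan-2-yl)methyl]-6-[methoxy(methyl)carbamoyl]cyclohex-2-ene-1,4-dicarboxylic acid; 1,6-cis, 5,6-cis, 4,5-trans | CCCCCCCCCCCCCCCCC1=C[C@@H](C(=O)O)[C@@H](C(=O)N(C)OC)[C@@H](CC2(CCCCCCCCCCCCCCCC)OCCO2)[C@@H]1C(=O)O | intermediate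
27 | dimethyl ester of 26 | CCCCCCCCCCCCCCCCC1=C[C@@H](C(=O)OC)[C@@H](C(=O)N(C)OC)[C@@H](CC2(CCCCCCCCCCCCCCCC)OCCO2)[C@@H]1C(=O)OC | intermediate
28 | methyl acetate | CC(=O)OC | starting material
29 | lithium enolate of methyl acetate | C=C(O[Li])OC | intermediate
30 | dimethyl 3-hexadecyl-5-[(2-hexadecyl-1,3-dioxolan-2-yl)methyl]-6-(3-methoxy-3-oxopropanoyl)cyclohex-2-ene-1,4-dicarboxylate; stereocentres as 27 | CCCCCCCCCCCCCCCCC1=C[C@@H](C(=O)OC)[C@@H](C(=O)CC(=O)OC)[C@@H](CC2(CCCCCCCCCCCCCCCC)OCCO2)[C@@H]1C(=O)OC | intermediate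
31 | dimethyl 3-hexadecyl-6-(3-methoxy-3-oxopropanoyl)-5-(2-oxooctadecyl)cyclohex-2-ene-1,4-dicarboxylate; stereocentres as 27 | CCCCCCCCCCCCCCCCC1=C[C@@H](C(=O)OC)[C@@H](C(=O)CC(=O)OC)[C@@H](CC(=O)CCCCCCCCCCCCCCCC)[C@@H]1C(=O)OC | intermediate
32 | trimethyl (4aR,5S,8R,8aS)-3,6-dihexadecyl-1-oxo-1,4,4a,5,8,8a-hexahydronaphthalene-2,5,8-tricarboxylate | CCCCCCCCCCCCCCCCC1=C[C@@H](C(=O)OC)[C@H]2C(=O)C(C(=O)OC)=C(CCCCCCCCCCCCCCCC)C[C@H]2[C@@H]1C(=O)OC | target

**Totals**
Total step count: 18. Longest linear sequence: 15 steps (steps 1–4, 7–10, 12–18).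

**Steps most likely to fail, with fallbacks**

Step 7. The intramolecular Michael closure may stall at the open adduct or give the C4a epimer. The fallback sets out from 8: the kinetic dienolate is silylated (LiN(i-Pr)2, Me3SiCl, THF, −78 °C) to the 2-(trimethylsilyloxy)diene F1. F1 is then heated with 12 in toluene at 110 °C. The concerted endo Diels–Alder cycloaddition, anti to the menthyloxy group, gives the same silyl enol ether, so the route is rejoined at 16.

Step 10. Enolisation must go to C7; deprotonation at C5 would be followed by β-elimination of the silyloxy group. The fallback sets out from 18: an in situ quench (LiN(i-Pr)2 with Me3SiCl present, THF, −78 °C) gives the C6–C7 trimethylsilyl enol ether F2. F2 can be purified from any C5–C6 isomer and is then converted with CsF and PhNTf2 in DME into the triflate, rejoining the route at 20.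

Step 17. A strongly basic ester enolate meets two epimerisable β,γ-unsaturated esters that can also slip into conjugation. The fallback sets out from 27: Cp2Zr(H)Cl in THF reduces only the Weinreb amide, giving the C1 aldehyde F3. SnCl2-catalysed Roskamp homologation of F3 with methyl diazoacetate in CH2Cl2 gives the β-keto ester under neutral conditions, rejoining the route at 30.

**Further compounds**
F1 | step 7 | (E)-2-hexadecyl-2-[4-(trimethylsilyloxy)penta-2,4-dien-1-yl]-1,3-dioxolane | C=C(O[Si](C)(C)C)/C=C/CC1(CCCCCCCCCCCCCCCC)OCCO1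
F2 | step 10 | C6–C7 trimethylsilyl enol ether of 18 | C[Si](C)(C)OC1=C[C@H]2[C@H](O[C@@H]3C[C@H](C)CC[C@H]3C(C)C)OC(=O)[C@H]2[C@@H](CC4(CCCCCCCCCCCCCCCC)OCCO4)[C@@H]1CO[Si](C)(C)C(C)(C)C
F3 | step 17 | dimethyl 6-formyl-3-hexadecyl-5-[(2-hexadecyl-1,3-dioxolan-2-yl)methyl]cyclohex-2-ene-1,4-dicarboxylate (stereocentres as 27) | CCCCCCCCCCCCCCCCC1=C[C@@H](C(=O)OC)[C@@H](C=O)[C@@H](CC2(CCCCCCCCCCCCCCCC)OCCO2)[C@@H]1C(=O)OC
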